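**Plan**

- Retrosynthesis: the four benzyl ethers come off last. Ring A of the 5-hydroxy-7-methoxychromone is then cut at C8–C8a and C4a–C5, giving a 2,3-diaryl-5-(phenylsulfonyl)pyran-4-one and 1,3-dimethoxy-1-(trimethylsilyloxy)buta-1,3-diene.
- Enabling feature: ring A carries OH on C5 and OMe on C7, with C6 and C8 unsubstituted. This is the 1,3-dioxygenation of the diene, and C4a/C8a are the C5=C6 alkene of a pyran-4-one, so the single O-methyl group is fixed by the ring-forming step.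
- The pyranone is cut at O1–C6/C5–C6 (one carbon from Me2NCH(OMe)2) and at C3–C4 (C-acylation with (phenylthio)acetyl chloride). Sulfur arrives with the building block, so no electrophilic halogenation is needed near the electron-rich dibenzyloxy ring. The aryl–CH2 bond is cut last (palladium-catalysed ketone α-arylation), leaving 3'-bromo-tri-O-benzylapigenin.
- Forward order of rings: the pyranone ring of the apigenin unit (aldol, oxidative cyclisation), then the monocyclic pyran-4-one, then ring A by benzannulation.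
- Stereochemistry: the target has no stereocentre; the stereocentres of intermediates 10 and 17 are erased by enolisation and aromatisation.

Key step: step 11

Remark on the chemistry: rotation about the C3–aryl bond of the target is taken as free, so no axial configuration is addressed. Compounds 10 and 17 are racemic, and 11 is of undefined alkene geometry.

**Route**

Step 1
Reactants: 1 3-bromo-4-hydroxybenzaldehyde
Product: 2 4-(benzyloxy)-3-bromobenzaldehyde
Conditions: BnBr, K2CO3, DMF, rt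
Reagents that add atoms: benzyl bromide, BrCc1ccccc1
Why: Williamson ether synthesis on an acidic para-formyl phenol should proceed cleanly at oxygen.

Step 2
Reactants: 3 2,4,6-trihydroxyacetophenone
Product: 4 1-[2,4-bis(benzyloxy)-6-hydroxyphenyl]ethanone
Conditions: BnBr (2.1 equiv), K2CO3, DMF, rt
Reagents that add atoms: benzyl bromide, BrCc1ccccc1
Why: Williamson ether synthesis in which the hydroxyl hydrogen-bonded to the acetyl carbonyl is the least nucleophilic, so the para and one ortho hydroxyl should be etherified and the chelated one kept.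

Step 3
Reactants: 2 4-(benzyloxy)-3-bromobenzaldehyde; 4 1-[2,4-bis(benzyloxy)-6-hydroxyphenyl]ethanone
Product: 5 (E)-1-[2,4-bis(benzyloxy)-6-hydroxyphenyl]-3-[4-(benzyloxy)-3-bromophenyl]prop-2-en-1-one
Conditions: KOH (aq), EtOH/THF, rt
Reagents that add atoms: none
Why: Claisen–Schmidt condensation of a methyl ketone with a non-enolisable aldehyde, with dehydration of the aldol giving the conjugated E alkene.

Step 4
Reactants: 5 (E)-1-[2,4-bis(benzyloxy)-6-hydroxyphenyl]-3-[4-(benzyloxy)-3-bromophenyl]prop-2-en-1-one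
Product: 6 5,7-bis(benzyloxy)-2-[4-(benzyloxy)-3-bromophenyl]chromen-4-one
Conditions: I2 (cat.), DMSO, 130 °C
Reagents that add atoms: none
Why: Iodine-catalysed oxidative cyclisation of a 2'-hydroxychalcone (6-endo oxa-Michael addition, α-iodination, loss of HI, with DMSO as terminal oxidant) is the standard entry to flavones and tolerates aryl bromides and benzyl ethers.

Step 5
Reactants: 6 5,7-bis(benzyloxy)-2-[4-(benzyloxy)-3-bromophenyl]chromen-4-one; 7 1-[4-(benzyloxy)phenyl]ethanone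
Product: 8 1-[4-(benzyloxy)phenyl]-2-{2-(benzyloxy)-5-[5,7-bis(benzyloxy)-4-oxochromen-2-yl]phenyl}ethanone
Conditions: Pd2(dba)3 (cat.), Xantphos, K3PO4, PhMe, 90 °C; 7 in excess
Reagents that add atoms: none
Why: Palladium-catalysed α-arylation of an aryl methyl ketone with an aryl bromide under a mild phosphate base should give the deoxybenzoin, and the ortho benzyloxy group of 6 should disfavour a second arylation.

Step 6
Reactants: 8 1-[4-(benzyloxy)phenyl]-2-{2-(benzyloxy)-5-[5,7-bis(benzyloxy)-4-oxochromen-2-yl]phenyl}ethanone; 9 (phenylthio)acetyl chloride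
Product: 10 1-[4-(benzyloxy)phenyl]-2-{2-(benzyloxy)-5-[5,7-bis(benzyloxy)-4-oxochromen-2-yl]phenyl}-4-(phenylthio)butane-1,3-dione (racemic, largely enolised)
Conditions: MgBr2·OEt2, i-Pr2NEt, CH2Cl2, 0 °C to rt
Reagents that add atoms: none
Why: Soft-enolisation C-acylation, in which the magnesium-bound enolate of the acidic deoxybenzoin is acylated at carbon and the product is held as a magnesium diketonate, should give the 2-aryl-1,3-diketone.

Step 7
Reactants: 10 1-[4-(benzyloxy)phenyl]-2-{2-(benzyloxy)-5-[5,7-bis(benzyloxy)-4-oxochromen-2-yl]phenyl}-4-(phenylthio)butane-1,3-dione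
Product: 12 2-[4-(benzyloxy)phenyl]-3-{2-(benzyloxy)-5-[5,7-bis(benzyloxy)-4-oxochromen-2-yl]phenyl}-5-(phenylthio)pyran-4-one, via enaminone 11 (not isolated)
Conditions: Me2NCH(OMe)2, PhMe, 90 °C; then AcOH, 80 °C
Reagents that add atoms: N,N-dimethylformamide dimethyl acetal, COC(OC)N(C)C
Why: Amide acetal condensation can only occur at the CH2 between carbonyl and sulfur, and the resulting enaminone should close to the 4-pyranone by 6-endo addition–elimination of the enol oxygen with loss of dimethylamine, the same cyclocondensation used for 3-substituted chromones.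

Step 8
Reactants: 12 2-[4-(benzyloxy)phenyl]-3-{2-(benzyloxy)-5-[5,7-bis(benzyloxy)-4-oxochromen-2-yl]phenyl}-5-(phenylthio)pyran-4-one
Product: 13 2-[4-(benzyloxy)phenyl]-3-{2-(benzyloxy)-5-[5,7-bis(benzyloxy)-4-oxochromen-2-yl]phenyl}-5-(phenylsulfonyl)pyran-4-one
Conditions: mCPBA (2.5 equiv), CH2Cl2, 0 °C to rt
Reagents that add atoms: mCPBA, O=C(OO)c1cccc(Cl)c1
Why: Peracid oxidation of an aryl vinyl sulfide to the sulfone should be far faster than any attack on the electron-poor pyranone, the flavone or the benzyl ethers.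

Step 9
Reactants: 14 methyl acetoacetate
Product: 15 methyl (E)-3-methoxybut-2-enoate
Conditions: HC(OMe)3, H2SO4 (cat.), MeOH, rt; distillation
Reagents that add atoms: trimethyl orthoformate, COC(OC)OC
Why: Acid-catalysed ketalisation followed by loss of methanol gives the conjugated enol ether, with the E isomer favoured thermodynamically.

Step 10
Reactants: 15 methyl (E)-3-methoxybut-2-enoate
Product: 16 (E)-1,3-dimethoxy-1-(trimethylsilyloxy)buta-1,3-diene
Conditions: LiN(i-Pr)2, THF, −78 °C; Me3SiCl; used crude after removal of salts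
Reagents that add atoms: chlorotrimethylsilane, C[Si](C)(C)Cl
Why: Kinetic γ-deprotonation of the β-methoxy enoate and O-silylation of the dienolate is the established preparation of this silyl ketene acetal diene.

Step 11
Reactants: 13 2-[4-(benzyloxy)phenyl]-3-{2-(benzyloxy)-5-[5,7-bis(benzyloxy)-4-oxochromen-2-yl]phenyl}-5-(phenylsulfonyl)pyran-4-one; 16 (E)-1,3-dimethoxy-1-(trimethylsilyloxy)buta-1,3-diene
Product: 19 2-[4-(benzyloxy)phenyl]-3-{2-(benzyloxy)-5-[5,7-bis(benzyloxy)-4-oxochromen-2-yl]phenyl}-5-hydroxy-7-methoxychromen-4-one, via cycloadduct 17 (not isolated), via silyl ether 18 (not isolated)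
Conditions: 16 (3 equiv), PhMe, 110 °C, sealed tube; then DBU, rt; then 1 M HCl, THF, rt
Reagents that add atoms: none
Why: Proposed new method: the C5=C6 bond of 13 is a β-alkoxy enone that also carries the sulfone, so C6 is strongly electrophilic; the CH2 terminus of the ketene acetal diene should bond there (future C8–C8a) while the ketene acetal carbon bonds to the sulfone-bearing C5 (future C4a–C5), either as an asynchronous [4+2] cycloaddition or as a Mukaiyama–Michael addition followed by closure of the sulfonyl-stabilised enolate on the silyloxy-oxocarbenium ion, giving the cis-fused adduct 17. The closest known reactions are the benzannulations of haloquinones with this diene, which give 1-hydroxy-3-methoxy arenes, and the cycloadditions of 3-sulfinyl- and 3-acylchromones with siloxydienes that lead to xanthones; a monocyclic sulfonylpyranone has not been used as the 2π partner. Ring A is the only ring closed, as a formal [4+2] process (in the stepwise limit a 6-exo-trig closure), and no stereocentre survives: 17 should lose methanol from its allylic mixed ketal (the C5 methoxy with a C8 hydrogen) and, with DBU, benzenesulfinic acid across C4a–C8a to give the aryl silyl ether 18, which dilute acid cleaves to the chelated C5 phenol. The step needs regioselectivity and site selectivity: matched polarity (nucleophilic diene CH2 to the oxygen-bearing, doubly activated C6) places the silyloxy carbon next to the C4 carbonyl and the methoxy carbon at C7, and the flavone C2=C3 and the tetrasubstituted pyranone C2=C3, which lack the sulfone, should not compete.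

Step 12
Reactants: 19 2-[4-(benzyloxy)phenyl]-3-{2-(benzyloxy)-5-[5,7-bis(benzyloxy)-4-oxochromen-2-yl]phenyl}-5-hydroxy-7-methoxychromen-4-one
Product: 20 5-hydroxy-3-[2-hydroxy-5-(5,7-dihydroxy-4-oxochromen-2-yl)phenyl]-2-(4-hydroxyphenyl)-7-methoxychromen-4-one
Conditions: H2 (1 atm), Pd/C, THF/MeOH, rt
Reagents that add atoms: none
Why: Hydrogenolysis of aryl benzyl ethers over Pd/C at ambient pressure should free the four phenols while leaving the chromone double bonds and the methyl ether untouched.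

**Compound list**

1 | 3-bromo-4-hydroxybenzaldehyde | O=Cc1ccc(O)c(Br)c1 | starting material
2 | 4-(benzyloxy)-3-bromobenzaldehyde | O=Cc1ccc(OCc2ccccc2)c(Br)c1 | intermediate
3 | 2,4,6-trihydroxyacetophenone | CC(=O)c1c(O)cc(O)cc1O | starting material
4 | 1-[2,4-bis(benzyloxy)-6-hydroxyphenyl]ethanone | CC(=O)c1c(O)cc(OCc2ccccc2)cc1OCc1ccccc1 | intermediate
5 | (E)-1-[2,4-bis(benzyloxy)-6-hydroxyphenyl]-3-[4-(benzyloxy)-3-bromophenyl]prop-2-en-1-one | O=C(/C=C/c1ccc(OCc2ccccc2)c(Br)c1)c1c(O)cc(OCc2ccccc2)cc1OCc1ccccc1 | intermediate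
6 | 5,7-bis(benzyloxy)-2-[4-(benzyloxy)-3-bromophenyl]chromen-4-one | O=c1cc(-c2ccc(OCc3ccccc3)c(Br)c2)oc2cc(OCc3ccccc3)cc(OCc3ccccc3)c12 | intermediate
7 | 1-[4-(benzyloxy)phenyl]ethanone (4'-(benzyloxy)acetophenone) | CC(=O)c1ccc(OCc2ccccc2)cc1 | starting material
8 | 1-[4-(benzyloxy)phenyl]-2-{2-(benzyloxy)-5-[5,7-bis(benzyloxy)-4-oxochromen-2-yl]phenyl}ethanone | O=C(Cc1cc(-c2cc(=O)c3c(OCc4ccccc4)cc(OCc4ccccc4)cc3o2)ccc1OCc1ccccc1)c1ccc(OCc2ccccc2)cc1 | intermediate
9 | (phenylthio)acetyl chloride | O=C(Cl)CSc1ccccc1 | starting material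
10 | 1-[4-(benzyloxy)phenyl]-2-{2-(benzyloxy)-5-[5,7-bis(benzyloxy)-4-oxochromen-2-yl]phenyl}-4-(phenylthio)butane-1,3-dione (racemic, largely enolised) | O=C(CSc1ccccc1)C(C(=O)c1ccc(OCc2ccccc2)cc1)c1cc(-c2cc(=O)c3c(OCc4ccccc4)cc(OCc4ccccc4)cc3o2)ccc1OCc1ccccc1 | intermediate
11 | 1-[4-(benzyloxy)phenyl]-2-{2-(benzyloxy)-5-[5,7-bis(benzyloxy)-4-oxochromen-2-yl]phenyl}-5-(dimethylamino)-4-(phenylthio)pent-4-ene-1,3-dione (alkene geometry not defined) | CN(C)C=C(Sc1ccccc1)C(=O)C(C(=O)c1ccc(OCc2ccccc2)cc1)c1cc(-c2cc(=O)c3c(OCc4ccccc4)cc(OCc4ccccc4)cc3o2)ccc1OCc1ccccc1 | intermediate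
12 | 2-[4-(benzyloxy)phenyl]-3-{2-(benzyloxy)-5-[5,7-bis(benzyloxy)-4-oxochromen-2-yl]phenyl}-5-(phenylthio)pyran-4-one | O=c1c(Sc2ccccc2)coc(-c2ccc(OCc3ccccc3)cc2)c1-c1cc(-c2cc(=O)c3c(OCc4ccccc4)cc(OCc4ccccc4)cc3o2)ccc1OCc1ccccc1 | intermediate
13 | 2-[4-(benzyloxy)phenyl]-3-{2-(benzyloxy)-5-[5,7-bis(benzyloxy)-4-oxochromen-2-yl]phenyl}-5-(phenylsulfonyl)pyran-4-one | O=c1c(S(=O)(=O)c2ccccc2)coc(-c2ccc(OCc3ccccc3)cc2)c1-c1cc(-c2cc(=O)c3c(OCc4ccccc4)cc(OCc4ccccc4)cc3o2)ccc1OCc1ccccc1 | intermediate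
14 | methyl acetoacetate | COC(=O)CC(C)=O | starting material
15 | methyl (E)-3-methoxybut-2-enoate | COC(=O)/C=C(\C)OC | intermediate
16 | (E)-1,3-dimethoxy-1-(trimethylsilyloxy)buta-1,3-diene | C=C(OC)/C=C(/O[Si](C)(C)C)OC | intermediate
17 | 2-[4-(benzyloxy)phenyl]-3-{2-(benzyloxy)-5-[5,7-bis(benzyloxy)-4-oxochromen-2-yl]phenyl}-5,7-dimethoxy-4a-(phenylsulfonyl)-5-(trimethylsilyloxy)-4a,5,8,8a-tetrahydrochromen-4-one (racemic, one enantiomer drawn; sulfonyl group and C8a hydrogen cis; C5 configuration not defined) | COC1=CC(OC)(O[Si](C)(C)C)[C@@]2(S(=O)(=O)c3ccccc3)C(=O)C(-c3cc(-c4cc(=O)c5c(OCc6ccccc6)cc(OCc6ccccc6)cc5o4)ccc3OCc3ccccc3)=C(-c3ccc(OCc4ccccc4)cc3)O[C@H]2C1 | intermediate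
18 | 2-[4-(benzyloxy)phenyl]-3-{2-(benzyloxy)-5-[5,7-bis(benzyloxy)-4-oxochromen-2-yl]phenyl}-7-methoxy-5-(trimethylsilyloxy)chromen-4-one | COc1cc(O[Si](C)(C)C)c2c(=O)c(-c3cc(-c4cc(=O)c5c(OCc6ccccc6)cc(OCc6ccccc6)cc5o4)ccc3OCc3ccccc3)c(-c3ccc(OCc4ccccc4)cc3)oc2c1 | intermediate
19 | 2-[4-(benzyloxy)phenyl]-3-{2-(benzyloxy)-5-[5,7-bis(benzyloxy)-4-oxochromen-2-yl]phenyl}-5-hydroxy-7-methoxychromen-4-one | COc1cc(O)c2c(=O)c(-c3cc(-c4cc(=O)c5c(OCc6ccccc6)cc(OCc6ccccc6)cc5o4)ccc3OCc3ccccc3)c(-c3ccc(OCc4ccccc4)cc3)oc2c1 | intermediate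
20 | 5-hydroxy-3-[2-hydroxy-5-(5,7-dihydroxy-4-oxochromen-2-yl)phenyl]-2-(4-hydroxyphenyl)-7-methoxychromen-4-one (CNP0284832.0) | COc1cc(O)c2c(=O)c(-c3cc(-c4cc(=O)c5c(O)cc(O)cc5o4)ccc3O)c(-c3ccc(O)cc3)oc2c1 | target

**Counts**

Total step count: 12.
Longest linear sequence: 9 steps (steps 1, 3, 4, 5, 6, 7, 8, 11, 12; from 1 to 20).

**Steps most likely to fail**

1. Step 11 (proposed new method). The diene may add only in the Michael sense without ring closure, the pyranone may open by retro-oxa-Michael reaction, or the diene may decompose thermally before it engages the hindered, partly aromatic dienophile. The fallback uses known chemistry, sets out from 6 and returns to the route at 20.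
   - Miyaura borylation of 6 (B2pin2, Pd(dppf)Cl2, KOAc, dioxane, 90 °C) would give 5,7-bis(benzyloxy)-2-[4-(benzyloxy)-3-(4,4,5,5-tetramethyl-1,3,2-dioxaborolan-2-yl)phenyl]chromen-4-one F1.
   - Separately, commercial 2'-hydroxy-4',6'-dimethoxyacetophenone and 4-(benzyloxy)benzaldehyde would be condensed (KOH, EtOH) to (E)-3-[4-(benzyloxy)phenyl]-1-(2-hydroxy-4,6-dimethoxyphenyl)prop-2-en-1-one F2.
   - F2 would be cyclised with I2 in DMSO to 2-[4-(benzyloxy)phenyl]-5,7-dimethoxychromen-4-one F3, and this lithiated and iodinated at C3 (LiN(i-Pr)2, THF, −78 °C; I2) to 2-[4-(benzyloxy)phenyl]-3-iodo-5,7-dimethoxychromen-4-one F4.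
   - Suzuki–Miyaura coupling of F1 with F4 (Pd(OAc)2, SPhos, K3PO4, PhMe/H2O, 90 °C) would give 2-[4-(benzyloxy)phenyl]-3-{2-(benzyloxy)-5-[5,7-bis(benzyloxy)-4-oxochromen-2-yl]phenyl}-5,7-dimethoxychromen-4-one F5.
   - BCl3 (CH2Cl2, −78 to 0 °C) would remove the four benzyl groups together with the carbonyl-chelated C5 methyl ether and leave the C7 methyl ether, reaching 20 directly; steps 6 to 12 would then not be needed.

2. Step 6. Acylation may take place at the enolate oxygen instead of carbon, or the crowded 2-aryl-1,3-diketone may be cleaved by retro-Claisen reaction during work-up. The fallback sets out from 8 and returns at 10. The lithium enolate of 8 (LiN(SiMe3)2, THF, −78 °C) would be added to (phenylthio)acetaldehyde to give 1-[4-(benzyloxy)phenyl]-2-{2-(benzyloxy)-5-[5,7-bis(benzyloxy)-4-oxochromen-2-yl]phenyl}-3-hydroxy-4-(phenylthio)butan-1-one F6 as a mixture of diastereomers. Oxidation of the secondary alcohol with Dess–Martin periodinane would give 10. The C–C bond is thus made by an aldol addition, where O-attack is not an issue.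

3. Step 7. Condensation at the weakly activated CH2 next to sulfur may be slow, allowing O-methylation of the enol or cleavage of the diketone by the amide acetal to compete. The fallback sets out from 10 and returns at 13. The sulfide would be oxidised first (mCPBA, CH2Cl2, 0 °C) to 1-[4-(benzyloxy)phenyl]-2-{2-(benzyloxy)-5-[5,7-bis(benzyloxy)-4-oxochromen-2-yl]phenyl}-4-(phenylsulfonyl)butane-1,3-dione F7. Its CH2 is flanked by carbonyl and sulfone and should condense with Me2NCH(OMe)2 at room temperature to 1-[4-(benzyloxy)phenyl]-2-{2-(benzyloxy)-5-[5,7-bis(benzyloxy)-4-oxochromen-2-yl]phenyl}-5-(dimethylamino)-4-(phenylsulfonyl)pent-4-ene-1,3-dione F8 (not isolated). Acetic acid would close F8 to 13, making compound 12 and step 8 unnecessary.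

**Further compounds**

F1 | step 11 | 5,7-bis(benzyloxy)-2-[4-(benzyloxy)-3-(4,4,5,5-tetramethyl-1,3,2-dioxaborolan-2-yl)phenyl]chromen-4-one | O=c1cc(-c2ccc(OCc3ccccc3)c(B3OC(C)(C)C(C)(C)O3)c2)oc2cc(OCc3ccccc3)cc(OCc3ccccc3)c12
F2 | step 11 | (E)-3-[4-(benzyloxy)phenyl]-1-(2-hydroxy-4,6-dimethoxyphenyl)prop-2-en-1-one | COc1cc(O)c(C(=O)/C=C/c2ccc(OCc3ccccc3)cc2)c(OC)c1
F3 | step 11 | 2-[4-(benzyloxy)phenyl]-5,7-dimethoxychromen-4-one | COc1cc(OC)c2c(=O)cc(-c3ccc(OCc4ccccc4)cc3)oc2c1
F4 | step 11 | 2-[4-(benzyloxy)phenyl]-3-iodo-5,7-dimethoxychromen-4-one | COc1cc(OC)c2c(=O)c(I)c(-c3ccc(OCc4ccccc4)cc3)oc2c1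
F5 | step 11 | 2-[4-(benzyloxy)phenyl]-3-{2-(benzyloxy)-5-[5,7-bis(benzyloxy)-4-oxochromen-2-yl]phenyl}-5,7-dimethoxychromen-4-one | COc1cc(OC)c2c(=O)c(-c3cc(-c4cc(=O)c5c(OCc6ccccc6)cc(OCc6ccccc6)cc5o4)ccc3OCc3ccccc3)c(-c3ccc(OCc4ccccc4)cc3)oc2c1
F6 | step 6 | 1-[4-(benzyloxy)phenyl]-2-{2-(benzyloxy)-5-[5,7-bis(benzyloxy)-4-oxochromen-2-yl]phenyl}-3-hydroxy-4-(phenylthio)butan-1-one (mixture of diastereomers) | O=C(c1ccc(OCc2ccccc2)cc1)C(C(O)CSc1ccccc1)c1cc(-c2cc(=O)c3c(OCc4ccccc4)cc(OCc4ccccc4)cc3o2)ccc1OCc1ccccc1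
F7 | step 7 | 1-[4-(benzyloxy)phenyl]-2-{2-(benzyloxy)-5-[5,7-bis(benzyloxy)-4-oxochromen-2-yl]phenyl}-4-(phenylsulfonyl)butane-1,3-dione | O=C(CS(=O)(=O)c1ccccc1)C(C(=O)c1ccc(OCc2ccccc2)cc1)c1cc(-c2cc(=O)c3c(OCc4ccccc4)cc(OCc4ccccc4)cc3o2)ccc1OCc1ccccc1
F8 | step 7 | 1-[4-(benzyloxy)phenyl]-2-{2-(benzyloxy)-5-[5,7-bis(benzyloxy)-4-oxochromen-2-yl]phenyl}-5-(dimethylamino)-4-(phenylsulfonyl)pent-4-ene-1,3-dione | CN(C)C=C(S(=O)(=O)c1ccccc1)C(=O)C(C(=O)c1ccc(OCc2ccccc2)cc1)c1cc(-c2cc(=O)c3c(OCc4ccccc4)cc(OCc4ccccc4)cc3o2)ccc1OCc1ccccc1
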